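I count.

| flask | solid monomer | initiator | temperature | remark | time |
|---|---|---|---|---|---|
| spring | 1.4 M | 2.7 mM | 72 °C | run made earlier |  |
| winter | 2.2 M | 2.7 mM | 100 °C | run made earlier |  |
| noon | 1 M | 1.4 mM | 72 °C | run made earlier |  |
| south | 1.0 M | 2.7 mM | 110 °C |  | 2.5 min |
| south-west | 1.0 M | 2.7 mM | 85 °C |  | 2.5 min |
| north | 1.0 M | 2.7 mM | 60 °C |  | 2.5 min |



| spring: time / min | spring: monomer in chains / % | winter: time / min | winter: monomer in chains / % | noon: time / min | noon: monomer in chains / % |
|---|---|---|---|---|---|
| 1.00 | 9.1 | 0.250 | 3.2 | 2.00 | 10.1 |
| 2.50 | 10.8 | 0.417 | 2.3 | 4.00 | 10.1 |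
| 4.00 | 12.7 | 0.667 | 3.7 | 5.00 | 12.8 |
| 6.00 | 14.0 | 1.33 | 3.4 | 8.00 | 13.1 |
| 10.0 | 12.9 | 2.50 | 2.9 | 10.0 | 12.6 |

(scatter of a reading: 1 percentage point)

- solid monomer is a solid; its amount is given per volume of the solution
- at the start none of the solid monomer is in solution

* the best flask by amount of monomer in chains, in percent of the solid monomer charged; "all alike" if 1.5 percentage points covers them all (south / south-west / north / all alike)
* amount of monomer in chains at the end, in percent of the solid monomer charged, south
* amount of monomer in chains at the end, in percent of the solid monomer charged, south-west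
* amount of monomer in chains at the end, in percent of the solid monomer charged, north

The spring and noon readings climb and then flatten, the look of dead-end polymerisation. The spring run tops out at 14.0% of its 1.4 M, which makes 72.6 molecules of monomer in chains for each molecule of initiator charged: the turnover count. The winter run stays near 3.2% of 2.2 M, a count of 26.1, so the count is smaller in the hotter run.

But can a count carry over to a different charge of solid? Spring holds 1.50 times the amount in chains of noon, and the square root of their initiator ratio is 1.39. Within the scatter I see no mark of the solid charged, so I carry the count.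

Taking one factor per degree, my counts are 18.1 for south, 45.1 for south-west and 113 for north. On 1.0 M these give 4.88%, 12.2% and 30.4%.

Yet I read a count as a ceiling, and the cold north flask may not reach it in 2.5 min. Spring has 65.0% of its top at 1.00 min, a lifetime of 0.953 min. Winter looks finished at its first reading, and I roughly grant it a lifetime of 0.125 min. Scaled per degree, north gets 2.27 min, so it reaches 66.7% of its ceiling, or 20.3%. North needs just 40.1% of its ceiling to pass south-west, and my share is larger, so I choose north.

The forecast differs: south-west, with 4%, 10.5% and 9% for south, south-west and north, its north lower than mine. It reasons that “hotter means a lower ceiling because the initiator burns out faster”.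

The flasks give 5.06% in south, 11.5% in south-west and 16.9% in north.

    solid monomer ⇌ free monomer, rate k1*(cs1 - [free monomer]) while solid is left; crystals form when [free monomer] > cs1 (solubility = 38.0 mM, k = 3.40 s⁻¹)
    free monomer + initiating radical → growing radical + monomer in chains (k = 2.70 × 10⁶ M⁻¹ s⁻¹, Ea = 22.0 kJ mol⁻¹)
    free monomer + growing radical → monomer in chains + growing radical, rate k3*[growing radical]*[free monomer] (k = 76000 M⁻¹ s⁻¹, Ea = 25.0 kJ mol⁻¹)
    initiator → 2 initiating radical (k = 0.0160 s⁻¹, Ea = 97.0 kJ mol⁻¹)
    2 growing radical → dead chain (k = 1.00 × 10⁸ M⁻¹ s⁻¹, Ea = 9.00 kJ mol⁻¹)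
    (constants at 60 °C)

North is best, with a turnover count of 62.4 against 18.7 in south, where the spring run read 72.6. The main reason north stops at its count is the pairing of two growing radicals into a dead chain: in the run with that step taken away, north gives 100% instead of 16.9%.

Readings and results are calculated from invented constants, noise included.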